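**Plan**
1. Cuts, in retrosynthetic order: the C6–O ester bond (acylation), the C6–H bond (ketone reduction), the C3=C3a bond (intramolecular Horner–Wadsworth–Emmons reaction), and then the C4–C5 and C6–C7 bonds together.
2. Enabling feature: in the cyclohexane ring, C6 lies 1,4 to C3a (a ketone carbon before the butenolide exists) and 1,3 to the C7a oxygen. C4 is therefore the only enolisable carbon of an isopropyl ketone, and C7–C7a–O is the imprint of a 2,2-disubstituted epoxide. A two-carbon unit that is a Michael acceptor at C5 and then an acyl-anion equivalent at C6 (a ketene dithioacetal S-oxide) can stitch the ring in one pot.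
3. Forward order: chiral epoxy ketone, then the carbocycle by Michael/epoxide-opening annulation, then the butenolide ring, then unmasking of the C6 ketone, reduction and palmitoylation.
4. Stereochemistry: C7a (R) comes from (S)-2-methylglycidol and is never a reacting centre. C6 (S) is set by equatorial hydride delivery to the C6 ketone, whose axial face is blocked by syn-axial methyl groups on C4 and C7a.

Key step: step 5

Remark (assumption): 1,1-bis(methylsulfanyl)ethene 6 is taken as a purchasable reagent; atom numbers in the text are those of the benzofuranone skeleton of the target (O1, C2, C3, C3a, C4 to C7, C7a).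

**Step 1**
Reactants: 1 (S)-2-methylglycidol
Product: 2 (2R)-2-methyloxirane-2-carbaldehyde
Conditions: TEMPO (cat.), PhI(OAc)2, CH2Cl2, 0 °C → rt; aq. NaHCO3 wash, dried solution used directly
Reagents that add atoms: none
Why: Nitroxyl-catalysed (TEMPO/oxoammonium) oxidation of a primary alcohol stops at the aldehyde under anhydrous conditions and does not touch the epoxide or the quaternary stereocentre, whose descriptor changes from S to R only because CHO outranks the ring CH2.

**Step 2**
Reactants: 2 (2R)-2-methyloxirane-2-carbaldehyde; 3 isopropylmagnesium chloride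
Product: 4 (1RS)-2-methyl-1-[(2R)-2-methyloxiran-2-yl]propan-1-ol
Conditions: i-PrMgCl, THF, −78 °C; aq. NH4Cl
Reagents that add atoms: isopropylmagnesium chloride, CC(C)[Mg]Cl
Why: Grignard 1,2-addition to the aldehyde is much faster than epoxide opening at −78 °C; the new carbinol centre forms as a mixture, which is harmless because step 3 oxidises it.

**Step 3**
Reactants: 4 (1RS)-2-methyl-1-[(2R)-2-methyloxiran-2-yl]propan-1-ol
Product: 5 2-methyl-1-[(2R)-2-methyloxiran-2-yl]propan-1-one
Conditions: Dess–Martin periodinane, CH2Cl2, 0 °C → rt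
Reagents that add atoms: none
Why: Dess–Martin oxidation of a secondary alcohol under near-neutral conditions should give the α,β-epoxy ketone without epoxide opening, and the quaternary C7a centre cannot epimerise.

**Step 4**
Reactants: 6 1,1-bis(methylsulfanyl)ethene
Product: 7 1-(methylsulfinyl)-1-(methylsulfanyl)ethene (racemic at sulfur)
Conditions: mCPBA (1.0 equiv), CH2Cl2, −78 → −20 °C
Reagents that add atoms: mCPBA, OOC(=O)c1cccc(Cl)c1
Why: Sulfide-to-sulfoxide oxidation by one equivalent of peracid at low temperature is faster than attack on the second, now deactivated, sulfur or on the alkene, and should give the two-carbon Michael acceptor.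

**Step 5**
Reactants: 5 2-methyl-1-[(2R)-2-methyloxiran-2-yl]propan-1-one; 7 1-(methylsulfinyl)-1-(methylsulfanyl)ethene
Product: 10 (2R)-2-hydroxy-2,6,6-trimethyl-4-(methylsulfinyl)-4-(methylsulfanyl)cyclohexan-1-one, via lithium enolate 8 (not isolated), via sulfur-stabilised carbanion 9 (not isolated)
Conditions: LiN(i-Pr)2 (1.05 equiv), THF, −78 → −30 °C; 7 added slowly at −78 °C, then → 0 °C (DMPU if needed); AcOH, −78 °C
Reagents that add atoms: 1-(methylsulfinyl)-1-(methylsulfanyl)ethene, C=C(SC)S(C)=O
Why: Proposed new method: LiN(i-Pr)2 removes the only α-hydrogen of 5 (the isopropyl methine; the other α-carbon is the quaternary epoxide carbon), the carbon terminus of the tetrasubstituted enolate 8 adds to the CH2 end of 7 and makes C4–C5 with the gem-dimethyl quaternary centre, and the sulfinyl- and sulfanyl-stabilised carbanion 9, an acyl-anion equivalent at C6, opens the epoxide at its CH2 carbon on warming and makes C6–C7 while it releases the C7a alkoxide. The closest known reaction types are the conjugate addition of enolates to ketene dithioacetal S-oxides with capture of the resulting carbanion by alkyl halides (Michael-initiated ring closure) and the ring closure of stabilised carbanions onto epoxides as in epoxynitrile cyclisations; their union on an epoxy ketone is the unproven part. The cyclohexanone ring closes by a 6-endo SN2 opening of the epoxide, for which C6, C7 and the leaving oxygen can line up in a chair-like array, whereas the 5-exo alternative would need substitution at the fully substituted C7a and is excluded. C7a is not a reacting centre (the C7–O bond breaks, the C7a–O bond stays), so its R configuration is carried over unchanged from 1, and the new stereocentres at C6 and sulfur are left uncontrolled on purpose because step 8 erases both. The step needs C- over O-alkylation of the enolate, which the soft acceptor favours, and cyclisation of 9 in preference to a second addition to 7 or to proton transfer, which the substrate secures because after the Michael addition both carbons next to the ketone are quaternary and no acidic C–H is within reach.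

**Step 6**
Reactants: 10 (2R)-2-hydroxy-2,6,6-trimethyl-4-(methylsulfinyl)-4-(methylsulfanyl)cyclohexan-1-one; 11 (diethoxyphosphoryl)acetic acid
Product: 12 (1R)-1,3,3-trimethyl-5-(methylsulfinyl)-5-(methylsulfanyl)-2-oxocyclohexyl (diethoxyphosphoryl)acetate
Conditions: DCC, DMAP (cat.), CH2Cl2, 0 °C → rt
Reagents that add atoms: (diethoxyphosphoryl)acetic acid, CCOP(=O)(OCC)CC(=O)O
Why: Carbodiimide (Steglich-type) esterification, in which the phosphonoacetic acid reacts through a ketene-like activated form and should therefore acylate even a tertiary α-ketol; no stereocentre is touched.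

**Step 7**
Reactants: 12 (1R)-1,3,3-trimethyl-5-(methylsulfinyl)-5-(methylsulfanyl)-2-oxocyclohexyl (diethoxyphosphoryl)acetate
Product: 13 (7aR)-4,4,7a-trimethyl-6-(methylsulfinyl)-6-(methylsulfanyl)-5,6,7,7a-tetrahydro-1-benzofuran-2(4H)-one
Conditions: NaH, THF, 0 °C → rt
Reagents that add atoms: none
Why: Intramolecular Horner–Wadsworth–Emmons olefination closes the five-membered lactone (5-exo attack of the phosphonate carbanion on the C3a ketone), the ring fixes the geometry of the C3=C3a bond, and the ketone has no α-hydrogen, so enolisation cannot compete.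

**Step 8**
Reactants: 13 (7aR)-4,4,7a-trimethyl-6-(methylsulfinyl)-6-(methylsulfanyl)-5,6,7,7a-tetrahydro-1-benzofuran-2(4H)-one
Product: 14 (7aR)-4,4,7a-trimethyl-5,7a-dihydro-1-benzofuran-2,6(4H,7H)-dione (dehydrololiolide)
Conditions: HClO4 (70% aq., cat.), MeCN/H2O, 0 °C, short contact time; NaHCO3 quench
Reagents that add atoms: water, O
Why: Acid-promoted hydrolysis of a dithioacetal S-oxide (loss of methanesulfenic acid to a thionium ion, addition of water, loss of methanethiol) should unmask the C6 ketone under conditions that leave the butenolide intact.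

**Step 9**
Reactants: 14 (7aR)-4,4,7a-trimethyl-5,7a-dihydro-1-benzofuran-2,6(4H,7H)-dione
Product: 15 (6S,7aR)-6-hydroxy-4,4,7a-trimethyl-5,6,7,7a-tetrahydro-1-benzofuran-2(4H)-one ((−)-loliolide)
Conditions: LiBH(s-Bu)3, THF, −78 °C; AcOH, −78 °C
Reagents that add atoms: none
Why: Kinetically controlled ketone reduction by a bulky trialkylborohydride: in the chair of 14 the C7a methyl and one C4 methyl are axial on the same face and block the axial path to C6, so hydride should enter equatorially and give the axial 6S alcohol cis to the C7a methyl, while the fully substituted β-carbon C3a suppresses conjugate reduction of the butenolide.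

**Step 10**
Reactants: 15 (6S,7aR)-6-hydroxy-4,4,7a-trimethyl-5,6,7,7a-tetrahydro-1-benzofuran-2(4H)-one; 16 hexadecanoyl chloride
Product: 17 (6S,7aR)-4,4,7a-trimethyl-2-oxo-2,4,5,6,7,7a-hexahydro-1-benzofuran-6-yl hexadecanoate ((−)-3-O-palmitoylloliolide)
Conditions: pyridine, DMAP (cat.), CH2Cl2, 0 °C → rt
Reagents that add atoms: hexadecanoyl chloride, CCCCCCCCCCCCCCCC(=O)Cl
Why: DMAP-catalysed acylation of the secondary alcohol by the acid chloride does not involve the C6–O bond and therefore proceeds with retention at C6.

**Compound list**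
1 | (S)-2-methylglycidol | OC[C@@]1(C)CO1 | starting material
2 | (2R)-2-methyloxirane-2-carbaldehyde | O=C[C@@]1(C)CO1 | intermediate
3 | isopropylmagnesium chloride | CC(C)[Mg]Cl | starting material
4 | (1RS)-2-methyl-1-[(2R)-2-methyloxiran-2-yl]propan-1-ol | CC(C)C(O)[C@@]1(C)CO1 | intermediate
5 | 2-methyl-1-[(2R)-2-methyloxiran-2-yl]propan-1-one | CC(C)C(=O)[C@@]1(C)CO1 | intermediate
6 | 1,1-bis(methylsulfanyl)ethene | C=C(SC)SC | starting material
7 | 1-(methylsulfinyl)-1-(methylsulfanyl)ethene (racemic at sulfur) | C=C(SC)S(C)=O | intermediate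
8 | lithium 2-methyl-1-[(2R)-2-methyloxiran-2-yl]prop-1-en-1-olate | CC(C)=C([O-])[C@@]1(C)CO1.[Li+] | intermediate (not isolated)
9 | [4,4-dimethyl-1-(methylsulfinyl)-1-(methylsulfanyl)-5-[(2R)-2-methyloxiran-2-yl]-5-oxopentyl]lithium | CS[C-](CC(C)(C)C(=O)[C@@]1(C)CO1)S(C)=O.[Li+] | intermediate (not isolated)
10 | (2R)-2-hydroxy-2,6,6-trimethyl-4-(methylsulfinyl)-4-(methylsulfanyl)cyclohexan-1-one (mixture at C4 and sulfur) | CC1(C)CC(SC)(S(C)=O)C[C@@](C)(O)C1=O | intermediate
11 | (diethoxyphosphoryl)acetic acid | CCOP(=O)(OCC)CC(=O)O | starting material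
12 | (1R)-1,3,3-trimethyl-5-(methylsulfinyl)-5-(methylsulfanyl)-2-oxocyclohexyl (diethoxyphosphoryl)acetate | CCOP(=O)(OCC)CC(=O)O[C@]1(C)CC(SC)(S(C)=O)CC(C)(C)C1=O | intermediate
13 | (7aR)-4,4,7a-trimethyl-6-(methylsulfinyl)-6-(methylsulfanyl)-5,6,7,7a-tetrahydro-1-benzofuran-2(4H)-one | CS(=O)C1(SC)CC(C)(C)C2=CC(=O)O[C@]2(C)C1 | intermediate
14 | (7aR)-4,4,7a-trimethyl-5,7a-dihydro-1-benzofuran-2,6(4H,7H)-dione | O=C1CC(C)(C)C2=CC(=O)O[C@]2(C)C1 | intermediate
15 | (6S,7aR)-6-hydroxy-4,4,7a-trimethyl-5,6,7,7a-tetrahydro-1-benzofuran-2(4H)-one | O[C@H]1CC(C)(C)C2=CC(=O)O[C@]2(C)C1 | intermediate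
16 | hexadecanoyl chloride | CCCCCCCCCCCCCCCC(=O)Cl | starting material
17 | (6S,7aR)-4,4,7a-trimethyl-2-oxo-2,4,5,6,7,7a-hexahydro-1-benzofuran-6-yl hexadecanoate | CCCCCCCCCCCCCCCC(=O)O[C@H]1CC(C)(C)C2=CC(=O)O[C@]2(C)C1 | target

**Step count and risks**
Total: 10 steps. Longest linear sequence: 9 steps (steps 1 to 3 and 5 to 10); step 4 is a one-step side branch.

Step 5 (Proposed new method). What may go wrong: sluggish or reversible conjugate addition of the hindered enolate, oligomerisation of the acceptor, or failure of the sulfur-stabilised carbanion to reach the epoxide carbon. The fallback sets out from 5 and returns at 14; it makes the two bonds in separate, individually known operations with a more electrophilic and thermally robust two-carbon unit. Enolate 8 is added to phenyl vinyl sulfone (THF, −78 °C, AcOH quench) to give the keto sulfone 2,2-dimethyl-1-[(2R)-2-methyloxiran-2-yl]-4-(phenylsulfonyl)butan-1-one F1. Deprotonation next to the sulfone (LiN(i-Pr)2, THF/DMPU, −78 → 0 °C) should close the ring by sulfonyl-carbanion opening of the epoxide to (2R)-2-hydroxy-2,6,6-trimethyl-4-(phenylsulfonyl)cyclohexan-1-one F2. The ketol is converted with Ph3P=C=C=O (toluene, 110 °C; addition of the hydroxyl group to the ketene ylide, then intramolecular Wittig reaction) into the butenolide (7aR)-4,4,7a-trimethyl-6-(phenylsulfonyl)-5,6,7,7a-tetrahydro-1-benzofuran-2(4H)-one F3. Oxidative desulfonylation (LiN(i-Pr)2, THF, −78 °C, then Me3SiOOSiMe3) should then give 14.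

Step 7. What may go wrong: the phosphonate carbanion may fail to attack the ketone carbon, which is flanked by two quaternary carbons, so that ester cleavage outruns olefination. The fallback sets out from 10 and returns at 13; it replaces the olefination by an intramolecular Reformatsky reaction with SmI2 (divalent samarium), which adds ester enolates to hindered ketones. Acylation of 10 with bromoacetyl bromide (pyridine, CH2Cl2, −20 °C) gives (1R)-1,3,3-trimethyl-5-(methylsulfinyl)-5-(methylsulfanyl)-2-oxocyclohexyl bromoacetate F4. SmI2 (THF, −78 °C) should close the lactone to (7aR)-3a-hydroxy-4,4,7a-trimethyl-6-(methylsulfinyl)-6-(methylsulfanyl)hexahydro-1-benzofuran-2(3H)-one F5 (either C3a epimer). Dehydration with methyl N-(triethylammoniosulfonyl)carbamate (Burgess reagent; the only β-hydrogens are on C3) should give 13.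

Step 8. What may go wrong: under the acid needed for hydrolysis, the product, a β-acyloxy ketone, may lose the lactone carboxylate by retro-oxa-Michael reaction, and ring opening and reclosure would scramble C7a. The fallback sets out from 13 and returns at 14; it replaces protic hydrolysis by deoxygenation and fast oxidative cleavage. Deoxygenation of the sulfoxide (PPh3, I2, NaI, MeCN, rt) gives the dithioketal (7aR)-4,4,7a-trimethyl-6,6-bis(methylsulfanyl)-5,6,7,7a-tetrahydro-1-benzofuran-2(4H)-one F6, which PhI(OCOCF3)2 in aqueous MeCN at 0 °C should cleave within minutes to 14.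

**Further compounds**
F1 | step 5 | 2,2-dimethyl-1-[(2R)-2-methyloxiran-2-yl]-4-(phenylsulfonyl)butan-1-one | CC(C)(CCS(=O)(=O)c1ccccc1)C(=O)[C@@]1(C)CO1
F2 | step 5 | (2R)-2-hydroxy-2,6,6-trimethyl-4-(phenylsulfonyl)cyclohexan-1-one (both C4 epimers) | CC1(C)CC(S(=O)(=O)c2ccccc2)C[C@@](C)(O)C1=O
F3 | step 5 | (7aR)-4,4,7a-trimethyl-6-(phenylsulfonyl)-5,6,7,7a-tetrahydro-1-benzofuran-2(4H)-one (both C6 epimers) | O=S(=O)(c1ccccc1)C1CC(C)(C)C2=CC(=O)O[C@]2(C)C1
F4 | step 7 | (1R)-1,3,3-trimethyl-5-(methylsulfinyl)-5-(methylsulfanyl)-2-oxocyclohexyl bromoacetate | O=C(CBr)O[C@]1(C)CC(SC)(S(C)=O)CC(C)(C)C1=O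
F5 | step 7 | (7aR)-3a-hydroxy-4,4,7a-trimethyl-6-(methylsulfinyl)-6-(methylsulfanyl)hexahydro-1-benzofuran-2(3H)-one (either C3a epimer) | CS(=O)C1(SC)CC(C)(C)C2(O)CC(=O)O[C@]2(C)C1
F6 | step 8 | (7aR)-4,4,7a-trimethyl-6,6-bis(methylsulfanyl)-5,6,7,7a-tetrahydro-1-benzofuran-2(4H)-one | CSC1(SC)CC(C)(C)C2=CC(=O)O[C@]2(C)C1
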